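## Analysis of the target

Target 23 is a (3Z,4S)-3-arylidene-4-benzyl-γ-butyrolactone. The lactone is numbered O1, C2(=O), C3, C4, C5, with C6 the exocyclic CH on C3 and C7 the benzylic CH2 on C4. Ring B on C7 is 4-hydroxy-3-methoxyphenyl. Ring A on C6 is C1' (on C6), C2'–H, C3'–OH, C4'–OH, C5'–OMe, C6'–H. C4 (S) is the only stereocentre. The C3=C6 bond is Z, with ring A cis to C2=O; this is the less stable geometry, so it has to be made under kinetic control and then kept away from strong acid, reversible nucleophilic addition and light. Sensitive groups are the free catechol of ring A, three phenols in all, and a lactone whose C4–H is γ to the carbonyl, so that strong base could racemise C4 or move the double bond into the ring. The synthesis is hard for two reasons: the Z alkene, and a ring A with three contiguous oxygens of which only the outer one (C5') is methylated, which by normal arene chemistry would need selective protection of a pyrogallol. The strategy rests on reading C3', C4' and C5' as the two alkoxy carbons and the carbonyl carbon of a squarate-derived cyclobutenone, with C2' as its fourth carbon and C1'/C6' supplied by a two-carbon alkyne. Ring A is then grown on C6 and C5' is born as its only free phenol.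

## Retrosynthetic reasoning

**23 to 22.** All three free OH groups at C3', C4' and C4 of ring B are masked as isopropyl ethers, which one Lewis-acid step should remove while the two methyl ethers stay. Ring B carries isopropyl rather than a silyl ether because an aryl silyl ether would not survive methoxide in the Stobbe step, the desilylation of the alkyne, or carbonate and a methylating agent. It also lets ring B share the final deprotection with ring A.

**22 to 21.** The C5' methyl is removed to leave phenol 21. Forward, this is a simple O-methylation of the only free phenol in the molecule, so no selectivity problem arises.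

**21 to 14 and 17 (key disconnection).** Ring A is cut at C1'–C2' and C5'–C6'. This gives the 2-stannyl diene 14 (C1' bears tin, C6' is its CH2) and the 4-chlorocyclobutenone 17 (its CHCl is C2', its two alkoxy carbons are C3' and C4', its carbonyl is C5'). No bond to C6 or within the lactone is cut, so the Z alkene and C4 are in place before the risky step. Forward, a cross-coupling has to join C1' to C2', and the four-membered ring then has to open and re-close to the phenol.

**17 to 16 to 15.** The chloride comes from the allylic alcohol 16, and 16 from mono-reduction of one carbonyl of diisopropyl squarate 15. Both isopropyl groups of 15 end up on C3' and C4', so the oxygen pattern is set by which carbonyl is reduced, and the two carbonyls of 15 are equivalent.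

**14 to 13.** The C–Sn bond and one C–H bond are removed to give the terminal enyne 13. Forward, hydrostannation has to place tin on the internal alkyne carbon, which is the usual preference of a terminal alkyne conjugated to an alkene and here also to a carbonyl.

**13 to 12 to 10 and 11.** The C6–C1' bond is cut between an sp2 and an sp carbon, giving the (Z)-enol tosylate 10 and trimethylsilylacetylene 11. Cross-coupling is stereoretentive, so the geometry of 10 becomes that of the target.

**10 to 9 to 7 and 8.** The tosylate is the sulfonylated enol of the 3-formyl lactone 9, made by Claisen condensation of lactone 7 with ethyl formate 8 (C3–C6 bond). The geometry is decided in the sulfonylation: a lithium-chelated enolate holds the enol oxygen cis to C2=O.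

**7 to 5 to 4 to 2 and 3.** The lactone is opened to the half-ester 5, whose stereocentre comes from hydrogenation of the Stobbe half-ester 4, made from aldehyde 2 and dimethyl succinate 3 (C4=C7 bond). C4 is thus set by a catalytic hydrogenation of a substrate class on which high selectivity is the rule, with the whole ring B skeleton already attached.

**2 to 1.** Aldehyde 2 is the isopropyl ether of vanillin 1.

## Alternatives that were turned down

**Alternative 1: enantioselective oxetane opening.**
- Disconnection: O1–C5, with C4 created from an achiral oxetane.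
- Forward key step: the (Z)-2-(oxetan-3-yl)-3-arylacrylic acid A1 cyclises under the chiral phosphoric acid TRIP. The carboxyl oxygen opens one of the two enantiotopic oxetane CH2 groups to give the 4-(hydroxymethyl) lactone A2.
- For: ring and stereocentre are formed in one metal-free catalytic step, with the arylidene already present.
- Against: A1 needs ring A cis to the carboxyl group before any ring holds it there, and it is then exposed to a Brønsted acid that can equilibrate a push-pull cinnamic acid. Ring A must be carried as a pre-differentiated pyrogallol with two silyl ethers. After the key step C7 is only a CH2OH, so ring B has to be attached by an sp3–sp2 coupling next to an allylic, β-hydrogen-bearing C4, where elimination competes.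
- Comparison: it is stronger in making C4 and the lactone in a single step and in avoiding tin. The chosen route instead sets C4 with ring B already attached and obtains the ring A oxygen pattern by construction.

**Alternative 2: desymmetrising Baeyer–Villiger oxidation.**
- Disconnection: oxygen insertion between C2 and C5 of a prochiral cyclobutanone.
- Forward key step: the 3-benzylcyclobutanone A3 is oxidised by cyclohexanone monooxygenase and O2, or by H2O2 with a chiral phosphoric acid, to the lactone A4.
- For: A3 is quickly reached from an allylarene by ketene cycloaddition, the oxidant is cheap, and A4 differs from lactone 7 only in its phenol protecting group. It would reach that stage in fewer steps than the Stobbe sequence and is stronger on that point.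
- Against: the benzyl group is remote from the reacting carbonyl, so small-molecule catalysts discriminate modestly; an enzyme has to be matched to the S series; and peroxide meets an electron-rich arene. More important, it solves only the lactone. The arylidene would then come from an aldol condensation, which favours ring A trans to C2=O, and from a selectively protected pyrogallol aldehyde.
- Comparison: it is a possible feeder for 7, not an answer to the two real problems. The chosen route uses a hydrogenation for C4 and spends its effort on the geometry and on ring A.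

**Alternative 3: hydrogenative enyne cyclisation.**
- Disconnection: C3–C4 together with C6–H and C7–H.
- Forward key step: the coniferyl arylpropiolate A5 takes up H2 over Rh(cod)2OTf and one enantiomer of BINAP. Oxidative cyclisation forms C3–C4 and hydrogenolysis of the rhodacycle gives the tris-silyl ether A6.
- For: the whole skeleton, C4 and the alkene are formed at once. The metallacycle places rhodium cis to C4, so ring A ends up cis to C2=O, which is the required geometry. The target would follow in about six steps, so on step economy this is clearly the stronger plan.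
- Against: the ester tether prefers the conformer in which alkyne and alkene cannot meet. The styrenyl alkene is 1,2-disubstituted, and the rhodacycle can undergo β-hydride elimination to a diene in place of hydrogenolysis. The ynoate and the styrene can also simply be hydrogenated. Ring A again has to be bought as a differentiated pyrogallol and turned into an arylpropiolic acid.
- Comparison: the chosen route is longer, but each step before the key step has precedent on its own substrate class, and its one exploratory step comes late and is backed by a cross-coupling from the same tosylate.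

Key step: step 12

Assumption: in step 3 the sense of induction is taken to follow that of Stobbe-type itaconate half-esters with Et-DuPhos–rhodium catalysts, the (R,R) ligand giving the (S)-2-substituted succinate; should the sense be the reverse, the equally available (S,S) ligand is used.

## Route

**Step 1**
Reactants: 1 vanillin (4-hydroxy-3-methoxybenzaldehyde)
Product: 2 4-isopropoxy-3-methoxybenzaldehyde
Conditions: 2-bromopropane, K2CO3, DMF, 70 °C
Reagents that add atoms: 2-bromopropane, CC(C)Br
Why: Williamson ether synthesis on a phenoxide; the isopropyl ether withstands every later base, palladium and tin step and is cleaved at the end together with those of ring A.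

**Step 2**
Reactants: 2 4-isopropoxy-3-methoxybenzaldehyde; 3 dimethyl succinate
Product: 4 (E)-4-(4-isopropoxy-3-methoxyphenyl)-3-(methoxycarbonyl)but-3-enoic acid
Conditions: NaOMe, MeOH, reflux; then aq. HCl
Reagents that add atoms: none
Why: Stobbe condensation; aldol addition, lactonisation onto the distal ester and E1cB opening give the half-ester with the free acid on the CH2 arm and the aryl group trans to the conjugated ester.

**Step 3**
Reactants: 4 (E)-4-(4-isopropoxy-3-methoxyphenyl)-3-(methoxycarbonyl)but-3-enoic acid
Product: 5 (S)-4-(4-isopropoxy-3-methoxyphenyl)-3-(methoxycarbonyl)butanoic acid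
Conditions: H2 (5 bar), [Rh(cod)((R,R)-Et-DuPhos)]BF4 (0.5 mol%), NaOMe (10 mol%), MeOH, rt; then dilute HCl
Reagents that add atoms: none
Why: Asymmetric hydrogenation of an itaconate-type half-ester with a cationic monovalent-rhodium bisphospholane catalyst; carboxylate and alkene chelate the metal and the ligand selects the alkene face, which sets the future C4 as S.

**Step 4**
Reactants: 5 (S)-4-(4-isopropoxy-3-methoxyphenyl)-3-(methoxycarbonyl)butanoic acid
Product: 7 (S)-4-(4-isopropoxy-3-methoxybenzyl)dihydrofuran-2(3H)-one, via hydroxy acid 6 (not isolated)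
Conditions: KOH (1 equiv), EtOH; CaCl2, NaBH4, EtOH, −10 °C → rt; then 2 M HCl, rt
Reagents that add atoms: none
Why: Ca(BH4)2 formed in the flask reduces the methyl ester but not the potassium carboxylate, and acidification closes the γ-lactone; the stereocentre is not enolisable at either stage and is carried over unchanged.

**Step 5**
Reactants: 7 (S)-4-(4-isopropoxy-3-methoxybenzyl)dihydrofuran-2(3H)-one; 8 ethyl formate
Product: 9 (S)-3-(hydroxymethylene)-4-(4-isopropoxy-3-methoxybenzyl)dihydrofuran-2(3H)-one (enol tautomer of the 3-formyl lactone)
Conditions: NaH, HCO2Et, cat. EtOH, THF, 0 °C → rt; then cold dilute HCl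
Reagents that add atoms: none
Why: Crossed Claisen condensation at the only enolisable position (C3), driven by formation of the stabilised sodium enolate; C4 is β to the carbonyl and untouched.

**Step 6**
Reactants: 9 (S)-3-(hydroxymethylene)-4-(4-isopropoxy-3-methoxybenzyl)dihydrofuran-2(3H)-one
Product: 10 (Z)-[(4S)-4-(4-isopropoxy-3-methoxybenzyl)-2-oxodihydrofuran-3(2H)-ylidene]methyl 4-methylbenzenesulfonate (sulfonate oxygen cis to C2=O)
Conditions: TsCl, N-methylimidazole, LiOH, MeCN, 0 °C
Reagents that add atoms: 4-toluenesulfonyl chloride, Cc1ccc(cc1)S(Cl)(=O)=O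
Why: Stereoselective enol tosylation of an α-formyl ester; lithium bridges the enolate oxygen and the lactone carbonyl, so the N-sulfonylimidazolium reagent traps the chelated enolate and the sulfonate ends up cis to C2=O.

**Step 7**
Reactants: 10 (Z)-enol tosylate; 11 trimethylsilylacetylene
Product: 12 (3Z,4S)-4-(4-isopropoxy-3-methoxybenzyl)-3-[3-(trimethylsilyl)prop-2-yn-1-ylidene]dihydrofuran-2(3H)-one
Conditions: PdCl2(PPh3)2 (3 mol%), CuI (5 mol%), iPr2NEt, THF, 40 °C
Reagents that add atoms: none
Why: Sonogashira coupling of a β-sulfonyloxy acrylate, which undergoes oxidative addition like a vinylogous mixed anhydride; coupling is stereoretentive and the hindered amine avoids addition–elimination at C6.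

**Step 8**
Reactants: 12 (3Z,4S)-silyl enyne
Product: 13 (3Z,4S)-4-(4-isopropoxy-3-methoxybenzyl)-3-(prop-2-yn-1-ylidene)dihydrofuran-2(3H)-one
Conditions: TBAF, AcOH, THF, 0 °C
Reagents that add atoms: none
Why: Fluoride-induced protodesilylation of an alkynylsilane; buffering with acetic acid keeps the medium non-basic, so the lactone, the γ-hydrogen at C4 and the Z alkene are not disturbed.

**Step 9**
Reactants: 13 (3Z,4S)-terminal enyne
Product: 14 (3Z,4S)-4-(4-isopropoxy-3-methoxybenzyl)-3-[2-(tributylstannyl)prop-2-en-1-ylidene]dihydrofuran-2(3H)-one
Conditions: Bu3SnH (slow addition), Pd(PPh3)4 (2 mol%), THF, 0 °C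
Reagents that add atoms: tributyltin hydride, CCCC[SnH](CCCC)CCCC
Why: Palladium-catalysed syn-hydrostannation; in a terminal alkyne conjugated to an alkene, and here polarised further by the lactone carbonyl, hydride goes to the terminal carbon and tin to the internal one, giving the 2-stannyl diene.

**Step 10**
Reactants: 15 diisopropyl squarate (3,4-diisopropoxycyclobut-3-ene-1,2-dione)
Product: 16 4-hydroxy-2,3-diisopropoxycyclobut-2-en-1-one (racemic)
Conditions: LiAlH(OtBu)3, THF, −78 → −20 °C; then sat. aq. NH4Cl, 0 °C
Reagents that add atoms: none
Why: 1,2-Reduction of one of two equivalent vinylogous-ester carbonyls by a bulky, mild hydride; the product is a vinylogous ester and is not reduced further at low temperature.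

**Step 11**
Reactants: 16 4-hydroxy-2,3-diisopropoxycyclobut-2-en-1-one
Product: 17 4-chloro-2,3-diisopropoxycyclobut-2-en-1-one (racemic)
Conditions: PPh3, CCl4, CH2Cl2, 0 °C → rt; Ph3PO precipitated with pentane, filtrate concentrated cold and used at once
Reagents that add atoms: carbon tetrachloride, ClC(Cl)(Cl)Cl
Why: Appel chlorination of an allylic alcohol under neutral conditions; chloride should settle on the CH carbon, because only that isomer keeps the conjugated vinylogous ester.

**Step 12**
Reactants: 14 (3Z,4S)-2-stannyl diene; 17 4-chloro-2,3-diisopropoxycyclobut-2-en-1-one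
Product: 21 (3Z,4S)-3-(3-hydroxy-4,5-diisopropoxybenzylidene)-4-(4-isopropoxy-3-methoxybenzyl)dihydrofuran-2(3H)-one (free OH at C5', isopropyl ethers at C3' and C4'), via dienylcyclobutenone 18 (not isolated), via dienylketene 19 (not isolated), via cyclohexadienone 20 (not isolated)
Conditions: Pd2(dba)3 (2.5 mol%), tri(2-furyl)phosphine (10 mol%), dioxane, 50 °C, then 90 °C
Reagents that add atoms: none
Why: Zerovalent palladium inserts into the allylic C–Cl bond of 17 to give an oxocyclobutenyl–palladium chloride, which transmetalates with stannane 14 and reductively eliminates at the unsubstituted CH terminus, joining C2' to C1' (18); the closest known reaction type is the palladium-catalysed coupling of 4-chlorocyclobutenones with alkenylstannanes followed by thermal benzannulation to phenols. Ring strain then drives conrotatory 4π opening of 18 to the dienylketene 19; only the rotamer with the dienyl group turned towards the ketene reacts on, and the other can revert to 18. Ring A closes by a thermal disrotatory 6π electrocyclisation in which the ketene carbon C5' bonds to the CH2 terminus C6', and the cyclohexa-2,4-dienone 20 enolises to the phenol. No stereocentre is created: the cyclobutenone CH of 18 becomes planar in the opening, and C4 is a remote spectator. The substitution pattern of the arene follows from connectivity, because C1' carries only one π bond (to C6') and no second 6π array exists; the C3=C6 alkene lies outside the pericyclic array and should keep its Z geometry at 90 °C or below. The selectivity that has to be secured is the site of reductive elimination on the oxocyclobutenyl ligand, which should be ensured by the steric contrast between the CH terminus and the isopropoxy-bearing terminus and by retention of the vinylogous ester. Tri(2-furyl)phosphine is chosen because transmetalation from a 1,1-disubstituted alkenylstannane is slow and has to outrun ionisation of the chloride.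

**Step 13**
Reactants: 21 (3Z,4S)-ring A phenol
Product: 22 (3Z,4S)-3-(3,4-diisopropoxy-5-methoxybenzylidene)-4-(4-isopropoxy-3-methoxybenzyl)dihydrofuran-2(3H)-one
Conditions: MeI, K2CO3, acetone, 40 °C
Reagents that add atoms: iodomethane, CI
Why: O-Methylation of the only free phenol; the C5' oxygen is meta to C1', so its phenoxide cannot open a quinone-methide path to alkene isomerisation, and carbonate is too weak to deprotonate C4.

**Step 14**
Reactants: 22 (3Z,4S)-tris(isopropyl) ether
Product: 23 (3Z,4S)-3-(3,4-dihydroxy-5-methoxybenzylidene)-4-(4-hydroxy-3-methoxybenzyl)dihydrofuran-2(3H)-one (target)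
Conditions: BCl3 (1 M in CH2Cl2, 6 equiv), CH2Cl2, −78 → 0 °C; then MeOH, aq. NaHCO3
Reagents that add atoms: none
Why: Lewis-acid dealkylation of aryl isopropyl ethers; the secondary alkyl group leaves as 2-chloropropane far faster than a methyl group does, so the two methyl ethers should stay, and low temperature limits rotation about C3=C6.

## Compound list

1 | vanillin | COc1cc(C=O)ccc1O | starting material
2 | 4-isopropoxy-3-methoxybenzaldehyde | COc1cc(C=O)ccc1OC(C)C | intermediate
3 | dimethyl succinate | COC(=O)CCC(=O)OC | starting material
4 | (E)-4-(4-isopropoxy-3-methoxyphenyl)-3-(methoxycarbonyl)but-3-enoic acid | COC(=O)/C(CC(=O)O)=C/c1ccc(OC(C)C)c(OC)c1 | intermediate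
5 | (S)-4-(4-isopropoxy-3-methoxyphenyl)-3-(methoxycarbonyl)butanoic acid | COc1cc(C[C@@H](CC(=O)O)C(=O)OC)ccc1OC(C)C | intermediate
6 | (S)-4-hydroxy-3-(4-isopropoxy-3-methoxybenzyl)butanoic acid (not isolated) | COc1cc(C[C@@H](CC(=O)O)CO)ccc1OC(C)C | intermediate
7 | (S)-4-(4-isopropoxy-3-methoxybenzyl)dihydrofuran-2(3H)-one | COc1cc(C[C@@H]2COC(=O)C2)ccc1OC(C)C | intermediate
8 | ethyl formate | CCOC=O | starting material
9 | (S)-3-(hydroxymethylene)-4-(4-isopropoxy-3-methoxybenzyl)dihydrofuran-2(3H)-one | COc1cc(C[C@@H]2COC(=O)C2=CO)ccc1OC(C)C | intermediate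
10 | (Z)-[(4S)-4-(4-isopropoxy-3-methoxybenzyl)-2-oxodihydrofuran-3(2H)-ylidene]methyl 4-methylbenzenesulfonate | COc1cc(C[C@@H]2COC(=O)/C2=C\OS(=O)(=O)c2ccc(C)cc2)ccc1OC(C)C | intermediate
11 | trimethylsilylacetylene | C#C[Si](C)(C)C | starting material
12 | (3Z,4S)-4-(4-isopropoxy-3-methoxybenzyl)-3-[3-(trimethylsilyl)prop-2-yn-1-ylidene]dihydrofuran-2(3H)-one | COc1cc(C[C@@H]2COC(=O)/C2=C\C#C[Si](C)(C)C)ccc1OC(C)C | intermediate
13 | (3Z,4S)-4-(4-isopropoxy-3-methoxybenzyl)-3-(prop-2-yn-1-ylidene)dihydrofuran-2(3H)-one | COc1cc(C[C@@H]2COC(=O)/C2=C\C#C)ccc1OC(C)C | intermediate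
14 | (3Z,4S)-4-(4-isopropoxy-3-methoxybenzyl)-3-[2-(tributylstannyl)prop-2-en-1-ylidene]dihydrofuran-2(3H)-one | COc1cc(C[C@@H]2COC(=O)/C2=C\C(=C)[Sn](CCCC)(CCCC)CCCC)ccc1OC(C)C | intermediate
15 | diisopropyl squarate | CC(C)OC1=C(OC(C)C)C(=O)C1=O | starting material
16 | 4-hydroxy-2,3-diisopropoxycyclobut-2-en-1-one (racemic) | CC(C)OC1=C(OC(C)C)C(=O)C1O | intermediate
17 | 4-chloro-2,3-diisopropoxycyclobut-2-en-1-one (racemic) | CC(C)OC1=C(OC(C)C)C(=O)C1Cl | intermediate
18 | (3Z,4S)-3-[2-(2,3-diisopropoxy-4-oxocyclobut-2-en-1-yl)prop-2-en-1-ylidene]-4-(4-isopropoxy-3-methoxybenzyl)dihydrofuran-2(3H)-one, both epimers at the cyclobutenone CH (not isolated) | COc1cc(C[C@@H]2COC(=O)/C2=C\C(=C)C2C(OC(C)C)=C(OC(C)C)C2=O)ccc1OC(C)C | intermediate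
19 | dienylketene from ring opening of 18, C1' and the ketene cis on the C2'=C3' bond (not isolated) | COc1cc(C[C@@H]2COC(=O)/C2=C\C(=C)/C=C(OC(C)C)\C(OC(C)C)=C=O)ccc1OC(C)C | intermediate
20 | (3Z,4S)-3-[(3,4-diisopropoxy-5-oxocyclohexa-1,3-dien-1-yl)methylidene]-4-(4-isopropoxy-3-methoxybenzyl)dihydrofuran-2(3H)-one (not isolated) | COc1cc(C[C@@H]2COC(=O)/C2=C\C2=CC(OC(C)C)=C(OC(C)C)C(=O)C2)ccc1OC(C)C | intermediate
21 | (3Z,4S)-3-(3-hydroxy-4,5-diisopropoxybenzylidene)-4-(4-isopropoxy-3-methoxybenzyl)dihydrofuran-2(3H)-one | COc1cc(C[C@@H]2COC(=O)/C2=C\c2cc(O)c(OC(C)C)c(OC(C)C)c2)ccc1OC(C)C | intermediate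
22 | (3Z,4S)-3-(3,4-diisopropoxy-5-methoxybenzylidene)-4-(4-isopropoxy-3-methoxybenzyl)dihydrofuran-2(3H)-one | COc1cc(C[C@@H]2COC(=O)/C2=C\c2cc(OC)c(OC(C)C)c(OC(C)C)c2)ccc1OC(C)C | intermediate
23 | (3Z,4S)-3-(3,4-dihydroxy-5-methoxybenzylidene)-4-(4-hydroxy-3-methoxybenzyl)dihydrofuran-2(3H)-one | COc1cc(C[C@@H]2COC(=O)/C2=C\c2cc(O)c(O)c(OC)c2)ccc1O | target

## Step count and least certain steps

Total: 14 steps. Longest linear sequence: 12 steps (steps 1 to 9, then 12 to 14). The two-step squarate branch (steps 10 and 11) joins at step 12.

**Step 12 (key step).**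
- What may go wrong: the chloride may ionise, helped by the alkoxy group on the neighbouring carbon, and collapse by loss of an isopropyl group before palladium and tin have joined the fragments. Transmetalation from the hindered 1,1-disubstituted stannane is slow, which invites cine-substitution at the CH2 terminus or homocoupling. Reductive elimination at the alkoxy-bearing terminus of the oxocyclobutenyl ligand would lead, after the same cascade, to a differently oxygenated arene.
- Fallback: it sets out from tosylate 10 and returns at 22, with ring A brought in ready-made. 3-Methoxycatechol F1 is alkylated with 2-bromopropane and K2CO3 to 1,2-diisopropoxy-3-methoxybenzene F2. C–H borylation with B2pin2, [Ir(cod)OMe]2 and 4,4'-di-tert-butyl-2,2'-bipyridine at the only CH not flanked by an oxygen gives 2-(3,4-diisopropoxy-5-methoxyphenyl)-4,4,5,5-tetramethyl-1,3,2-dioxaborolane F3. Stereoretentive Suzuki–Miyaura coupling of F3 with 10 (Pd(OAc)2, SPhos, K3PO4, THF–water) gives 22 directly.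

**Step 11.**
- What may go wrong: loss of the chloride during concentration or on silica, through ionisation and dealkylation or hydrolysis towards the cyclobutenedione, because the leaving group sits on a carbon whose cation is stabilised by the alkoxy group.
- Fallback: it sets out from 16 and returns at 21, using a poorer leaving group and a different coupling class. Acetylation (Ac2O, pyridine, cat. DMAP) gives 4-acetoxy-2,3-diisopropoxycyclobut-2-en-1-one F4. F4 is coupled with stannane 14 as an allylic acetate (Pd2(dba)3, LiCl, DMF, 50 °C, then 90 °C), and the same electrocyclic cascade gives 21.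

**Step 9.**
- What may go wrong: delivery of tin to the terminal carbon, giving the linear dienylstannane, or conjugate hydride delivery to the unsaturated lactone, since the tin hydride and Pd(PPh3)4 also reduce electron-poor alkenes.
- Fallback: it sets out from 13 and returns at 14, using no hydride. Syn-addition of hexabutylditin across the alkyne (Pd(PPh3)4, THF, reflux) gives (3Z,4S)-3-[(Z)-2,3-bis(tributylstannyl)prop-2-en-1-ylidene]-4-(4-isopropoxy-3-methoxybenzyl)dihydrofuran-2(3H)-one F5. One equivalent of HCl in CH2Cl2 at −78 °C removes the terminal tin selectively, because ipso-protonation there leaves the cation β to the remaining tin, and gives 14.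

**Step 6.**
- What may go wrong: sulfonylation through the non-chelated enolate, placing the sulfonate trans to C2=O. The five-membered ring widens the distance between the two oxygens, so the lithium chelate is weaker than in open-chain α-formyl esters.
- Fallback: it sets out from 9 and returns at 22, fixing the geometry at the end by light. Non-chelating tosylation (TsCl, N-methylimidazole, Et3N) gives (E)-[(4S)-4-(4-isopropoxy-3-methoxybenzyl)-2-oxodihydrofuran-3(2H)-ylidene]methyl 4-methylbenzenesulfonate F6. The conditions of steps 7 to 9, 12 and 13 then give in turn: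
  - the (3E,4S)-silyl enyne F7;
  - the (3E,4S)-terminal enyne F8;
  - the (3E,4S)-2-stannyl diene F9;
  - (3E,4S)-3-(3-hydroxy-4,5-diisopropoxybenzylidene)-4-(4-isopropoxy-3-methoxybenzyl)dihydrofuran-2(3H)-one F10;
  - (3E,4S)-3-(3,4-diisopropoxy-5-methoxybenzylidene)-4-(4-isopropoxy-3-methoxybenzyl)dihydrofuran-2(3H)-one F11.

  Irradiation of F11 at about 350 nm in acetonitrile, a known photoisomerisation of α-arylidene lactones, should enrich the Z isomer 22, whose aryl ring is twisted by the carbonyl oxygen and absorbs less. 22 is separated and the rest re-irradiated.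

**Step 14.**
- What may go wrong: rotation about C3=C6 in the Lewis-acid complex, where the C4' oxygen and the coordinated carbonyl give the alkene push-pull character, or chelation-assisted loss of a methyl ether next to a newly freed oxygen.
- Fallback: it sets out from 22 and returns at 23. The deprotection is run as above. Any (3E,4S)-3-(3,4-dihydroxy-5-methoxybenzylidene)-4-(4-hydroxy-3-methoxybenzyl)dihydrofuran-2(3H)-one F12 that forms is separated and photoisomerised under argon (350 nm, degassed acetonitrile) to 23, so that the geometry is restored after, not preserved through, the Lewis-acid step.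

## Further compounds

F1 | step 12 | 3-methoxycatechol | COc1cccc(O)c1O
F2 | step 12 | 1,2-diisopropoxy-3-methoxybenzene | COc1cccc(OC(C)C)c1OC(C)C
F3 | step 12 | 2-(3,4-diisopropoxy-5-methoxyphenyl)-4,4,5,5-tetramethyl-1,3,2-dioxaborolane | COc1cc(B2OC(C)(C)C(C)(C)O2)cc(OC(C)C)c1OC(C)C
F4 | step 11 | 4-acetoxy-2,3-diisopropoxycyclobut-2-en-1-one (racemic) | CC(=O)OC1C(=O)C(OC(C)C)=C1OC(C)C
F5 | step 9 | (3Z,4S)-3-[(Z)-2,3-bis(tributylstannyl)prop-2-en-1-ylidene]-4-(4-isopropoxy-3-methoxybenzyl)dihydrofuran-2(3H)-one | COc1cc(C[C@@H]2COC(=O)/C2=C\C(\[Sn](CCCC)(CCCC)CCCC)=C\[Sn](CCCC)(CCCC)CCCC)ccc1OC(C)C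
F6 | step 6 | (E)-[(4S)-4-(4-isopropoxy-3-methoxybenzyl)-2-oxodihydrofuran-3(2H)-ylidene]methyl 4-methylbenzenesulfonate | COc1cc(C[C@@H]2COC(=O)/C2=C/OS(=O)(=O)c2ccc(C)cc2)ccc1OC(C)C
F7 | step 6 | (3E,4S)-4-(4-isopropoxy-3-methoxybenzyl)-3-[3-(trimethylsilyl)prop-2-yn-1-ylidene]dihydrofuran-2(3H)-one | COc1cc(C[C@@H]2COC(=O)/C2=C/C#C[Si](C)(C)C)ccc1OC(C)C
F8 | step 6 | (3E,4S)-4-(4-isopropoxy-3-methoxybenzyl)-3-(prop-2-yn-1-ylidene)dihydrofuran-2(3H)-one | COc1cc(C[C@@H]2COC(=O)/C2=C/C#C)ccc1OC(C)C
F9 | step 6 | (3E,4S)-4-(4-isopropoxy-3-methoxybenzyl)-3-[2-(tributylstannyl)prop-2-en-1-ylidene]dihydrofuran-2(3H)-one | COc1cc(C[C@@H]2COC(=O)/C2=C/C(=C)[Sn](CCCC)(CCCC)CCCC)ccc1OC(C)C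
F10 | step 6 | (3E,4S)-3-(3-hydroxy-4,5-diisopropoxybenzylidene)-4-(4-isopropoxy-3-methoxybenzyl)dihydrofuran-2(3H)-one | COc1cc(C[C@@H]2COC(=O)/C2=C/c2cc(O)c(OC(C)C)c(OC(C)C)c2)ccc1OC(C)C
F11 | step 6 | (3E,4S)-3-(3,4-diisopropoxy-5-methoxybenzylidene)-4-(4-isopropoxy-3-methoxybenzyl)dihydrofuran-2(3H)-one | COc1cc(C[C@@H]2COC(=O)/C2=C/c2cc(OC)c(OC(C)C)c(OC(C)C)c2)ccc1OC(C)C
F12 | step 14 | (3E,4S)-3-(3,4-dihydroxy-5-methoxybenzylidene)-4-(4-hydroxy-3-methoxybenzyl)dihydrofuran-2(3H)-one | COc1cc(C[C@@H]2COC(=O)/C2=C/c2cc(O)c(O)c(OC)c2)ccc1O
A1 | alternative 1 | (Z)-3-[3,4-bis(tert-butyldimethylsilyloxy)-5-methoxyphenyl]-2-(oxetan-3-yl)acrylic acid | OC(=O)/C(=C\c1cc(O[Si](C)(C)C(C)(C)C)c(O[Si](C)(C)C(C)(C)C)c(OC)c1)C1COC1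
A2 | alternative 1 | (3Z,4R)-3-[3,4-bis(tert-butyldimethylsilyloxy)-5-methoxybenzylidene]-4-(hydroxymethyl)dihydrofuran-2(3H)-one | OC[C@@H]1COC(=O)/C1=C\c1cc(O[Si](C)(C)C(C)(C)C)c(O[Si](C)(C)C(C)(C)C)c(OC)c1
A3 | alternative 2 | 3-[4-(tert-butyldimethylsilyloxy)-3-methoxybenzyl]cyclobutan-1-one | COc1cc(CC2CC(=O)C2)ccc1O[Si](C)(C)C(C)(C)C
A4 | alternative 2 | (S)-4-[4-(tert-butyldimethylsilyloxy)-3-methoxybenzyl]dihydrofuran-2(3H)-one | COc1cc(C[C@@H]2COC(=O)C2)ccc1O[Si](C)(C)C(C)(C)C
A5 | alternative 3 | (E)-3-[4-(tert-butyldimethylsilyloxy)-3-methoxyphenyl]allyl 3-[3,4-bis(tert-butyldimethylsilyloxy)-5-methoxyphenyl]propiolate | COc1cc(/C=C/COC(=O)C#Cc2cc(O[Si](C)(C)C(C)(C)C)c(O[Si](C)(C)C(C)(C)C)c(OC)c2)ccc1O[Si](C)(C)C(C)(C)C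
A6 | alternative 3 | (3Z,4S)-3-[3,4-bis(tert-butyldimethylsilyloxy)-5-methoxybenzylidene]-4-[4-(tert-butyldimethylsilyloxy)-3-methoxybenzyl]dihydrofuran-2(3H)-one | COc1cc(C[C@@H]2COC(=O)/C2=C\c2cc(O[Si](C)(C)C(C)(C)C)c(O[Si](C)(C)C(C)(C)C)c(OC)c2)ccc1O[Si](C)(C)C(C)(C)C
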